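**Assumptions (one line each):** The carbinol is (R), read from the SMILES and checked against CIP priorities O > aryl > CH2. The alkene is E. Compounds 1, 2, 4, 5 and 8 are commercial.

## Retrosynthetic overview
- Target ← global aryl methyl ether cleavage ← 22-membered macrocycle, formed last by E-selective ring-closing metathesis (RCM) of a terminal diene that carries the free (R)-benzylic alcohol.
- The (R) alcohol comes from asymmetric transfer hydrogenation of the aryl alkyl ketone. That ketone comes from a Grignard addition to an aldehyde followed by oxidation.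
- The aldehyde is a diaryl ether made by a Cu-catalysed Ullmann coupling of syringaldehyde with 3,5-dibromoanisole. The remaining Ar–Br is alkylated with a hept-6-enyl-9-BBN reagent by Suzuki coupling.
- Order of ring formation: the two arenes are linked through the diaryl ether first, and the macrocycle is closed last by RCM.

## Route

**Step 1**
Reactants: 1 (3,5-dibromoanisole, 3 equiv) and 2 (syringaldehyde)
Product: 3 (4-(3-bromo-5-methoxyphenoxy)-3,5-dimethoxybenzaldehyde)
Conditions: CuI (10 mol%), picolinic acid (20 mol%), K3PO4, DMSO, 90 °C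
Reagents that add atoms: none
Why: Cu/picolinic acid Ullmann C–O coupling tolerates the hindered 2,6-dimethoxyphenol and the electron-rich aryl bromide. Excess dibromide limits double arylation, and no stereocenter is involved.

**Step 2**
Reactants: 4 (1,6-heptadiene, 3 equiv) and 5 (9-BBN-H)
Product: 6 (9-(hept-6-en-1-yl)-9-BBN)
Conditions: THF, 0 °C to rt, 3 h; used in situ
Reagents that add atoms: none
Why: 9-BBN hydroborates the terminal alkene selectively and anti-Markovnikov. Excess diene suppresses bis-hydroboration, and the product is a B-alkyl Suzuki partner.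

**Step 3**
Reactants: 3 and 6
Product: 7 (4-[3-(hept-6-en-1-yl)-5-methoxyphenoxy]-3,5-dimethoxybenzaldehyde)
Conditions: Pd(dppf)Cl2 (5 mol%), aq. K3PO4, THF, 65 °C
Reagents that add atoms: none
Why: B-alkyl Suzuki–Miyura coupling (C(sp2)–C(sp3)). The aldehyde, the ethers and the terminal alkene survive, and there is no stereocenter.

**Step 4**
Reactants: 7 and 8 (8-bromooct-1-ene, converted beforehand to oct-7-en-1-ylmagnesium bromide with Mg in THF)
Product: 9 (racemic 1-aryl-non-8-en-1-ol)
Conditions: CH2=CH(CH2)6MgBr, THF, 0 °C to rt; then aq. NH4Cl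
Reagents that add atoms: none (the Grignard reagent is compound 8 activated by Mg, and NH4Cl only protonates)
Why: Grignard 1,2-addition to the aldehyde. Nothing else in 7 reacts with the Grignard, and the new carbinol is racemic and is reset in step 6.

**Step 5**
Reactants: 9
Product: 10 (1-aryl-non-8-en-1-one)
Conditions: Dess–Martin periodinane, CH2Cl2, rt, 1 h
Reagents that add atoms: none
Why: Mild oxidation of the benzylic secondary alcohol to the ketone, which removes the racemic stereocenter. The alkenes and electron-rich arenes are untouched.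

**Step 6**
Reactants: 10
Product: 11 ((R)-1-aryl-non-8-en-1-ol)
Conditions: RuCl[(R,R)-TsDPEN](p-cymene) (2 mol%), HCOOH/Et3N (5:2), CH2Cl2, 30 °C, 24–48 h
Reagents that add atoms: none (the hydride comes from formate and CO2 is lost)
Why: Noyori asymmetric transfer hydrogenation. The (R,R)-catalyst delivers hydride to the Re/Si face, as for acetophenone to (R)-1-phenylethanol, and sets the (R) carbinol in about 95% ee. The C=C bonds are not reduced.

**Step 7**
Reactants: 11
Product: 12 (macrocyclic trimethyl ether, E-alkene)
Conditions: Grubbs II (5–10 mol%), toluene, 2 mM, 60–80 °C, N2 sweep, 12 h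
Reagents that add atoms: none (ethylene is lost)
Why: Ring-closing metathesis of the two terminal alkenes gives the 22-membered ring, with the E isomer favoured thermodynamically. The free secondary alcohol is tolerated and the stereocenter is not touched. Any Z isomer is removed on AgNO3–silica.

**Step 8**
Reactants: 12
Product: 13 (target)
Conditions: NaSEt (10 equiv), DMF, 150 °C, 6 h; then 1 M HCl to pH 3
Reagents that add atoms: none (EtSMe is lost and HCl only protonates)
Why: Thiolate SN2 demethylation of the three aryl methyl ethers. It leaves the E-alkene, the diaryl ether and the benzylic alcohol alone, and avoids the benzylic ionisation and racemisation risk of BBr3.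

## Compound list
1 | 3,5-dibromoanisole | COc1cc(Br)cc(Br)c1 | starting material
2 | syringaldehyde | COc1cc(C=O)cc(OC)c1O | starting material
3 | 4-(3-bromo-5-methoxyphenoxy)-3,5-dimethoxybenzaldehyde | COc1cc(Br)cc(Oc2c(OC)cc(C=O)cc2OC)c1 | intermediate
4 | 1,6-heptadiene | C=CCCCC=C | starting material
5 | 9-BBN-H (9-borabicyclo[3.3.1]nonane) | B1C2CCCC1CCC2 | starting material
6 | 9-(hept-6-en-1-yl)-9-BBN | C=CCCCCCB1C2CCCC1CCC2 | intermediate
7 | 4-[3-(hept-6-en-1-yl)-5-methoxyphenoxy]-3,5-dimethoxybenzaldehyde | C=CCCCCCc1cc(OC)cc(Oc2c(OC)cc(C=O)cc2OC)c1 | intermediate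
8 | 8-bromooct-1-ene | C=CCCCCCCBr | starting material
9 | (±)-1-aryl-non-8-en-1-ol | C=CCCCCCCC(O)c1cc(OC)c(Oc2cc(OC)cc(CCCCCC=C)c2)c(OC)c1 | intermediate
10 | 1-aryl-non-8-en-1-one | C=CCCCCCCC(=O)c1cc(OC)c(Oc2cc(OC)cc(CCCCCC=C)c2)c(OC)c1 | intermediate
11 | (R)-1-aryl-non-8-en-1-ol | C=CCCCCCC[C@@H](O)c1cc(OC)c(Oc2cc(OC)cc(CCCCCC=C)c2)c(OC)c1 | intermediate
12 | macrocyclic trimethyl ether | COc1cc2cc(c1)Oc1c(OC)cc(cc1OC)[C@H](O)CCCCCC/C=C/CCCCC2 | intermediate
13 | target | Oc1cc2cc(c1)Oc1c(O)cc(cc1O)[C@H](O)CCCCCC/C=C/CCCCC2 | target

**Total step count:** 8 steps.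
**Longest linear sequence:** 7 steps (1 → 3 → 7 → 9 → 10 → 11 → 12 → 13).

## Three steps most likely to fail
1. **Step 7 (RCM).** It may give poor yield, oligomers, or an E/Z mixture.
   Fallback: make the diyne analogue and close it by ring-closing alkyne metathesis. Then reduce the alkyne to the E-alkene with Ru-catalysed trans-hydrosilylation followed by protodesilylation.
2. **Step 8 (triple demethylation).** The second ortho-OMe is slow to cleave once the ring carries a phenoxide.
   Fallback: acetylate the benzylic OH, cleave all three methyl ethers with BBr3 at –78 to 0 °C, and remove the acetate with K2CO3/MeOH.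
3. **Step 1 (Ullmann diaryl ether).** The phenol is hindered, and mono-arylation of the dibromide is only statistical.
   Fallback: Chan–Lam coupling of 2 with (3-bromo-5-methoxyphenyl)boronic acid, using Cu(OAc)2, pyridine, 4 Å molecular sieves and air.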